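About 0.287 min⁻¹: that is how fast target turns into isomer of the product at 90 °C, read from the delta run between 1.33 min and 3.00 min as isomer gained over mean target times elapsed time. The four flasks differ in how the second substrate goes in and in temperature, and we want target's share of target plus isomer.

in all of them: starting material 0.032 M

| run | partner | second substrate | third substrate | protic impurity | temperature | remark | time |
|---|---|---|---|---|---|---|---|
| beta | 0.032 M | 0.032 M | 0.032 M | 9.6 mM | 75 °C | run made earlier |  |
| gamma | 0.032 M | 0.032 M | 0.032 M | 13 mM | 90 °C | run made earlier |  |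
| theta | 0.032 M | 0.032 M | 0.032 M | 21 mM | 75 °C | run made earlier |  |
| delta | 0.064 M | 0.032 M | 0.032 M | 9.6 mM | 90 °C | run made earlier |  |
| alder | 0.0320 M | 0.0320 M (fed, over 10 s) | 0.0320 M | 9.60 mM | 90 °C | all else is in the flask from the start; the feed brings no volume worth counting | 2.5 min |
| ash | 0.0320 M | 0.0320 M (fed, over 1.5 min) | 0.0320 M | 9.60 mM | 90 °C | all else is in the flask from the start; the feed brings no volume worth counting | 2.5 min |
| cedar | 0.0320 M | 0.0320 M | 0.0320 M | 9.60 mM | 90 °C | everything together at the start | 2.5 min |
| larch | 0.0320 M | 0.0320 M (fed, over 1.5 min) | 0.0320 M | 9.60 mM |  | the addition at 70 °C, then warmed to 90 °C; the feed brings no volume worth counting | 2.5 min |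

- beta (time / min: target / %, isomer of the product / %): 0.333: 8.7, 0; 0.667: 16.1, 1.3; 1.00: 21.7, 1.3; 2.00: 30.9, 2.4; 3.00: 35.1, 5.4
- gamma (time / min: target / %, isomer of the product / %): 0.500: 19.5, 2.5; 1.00: 23.6, 5.0; 1.50: 28.4, 7.6; 2.00: 29.1, 12.5; 2.50: 25.2, 16.5; 3.00: 25.9, 18.6
- theta (time / min: target / %, isomer of the product / %): 0.500: 12.4, 0.5; 0.833: 18.4, 0.5; 1.33: 25.5, 0.7; 2.00: 29.1, 3.6; 4.00: 32.7, 6.1; 6.00: 31.6, 13.9
- delta (time / min: target / %, isomer of the product / %): 0.250: 22.1, 0.4; 0.833: 45.5, 6.5; 1.33: 48.9, 12.1; 2.00: 46.1, 22.5; 3.00: 43.8, 34.3

(each reading ± 1 percentage point)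

- candidate steps: third substrate + partner -> third product; partner + protic impurity -> quenched reagent; starting material + partner -> target; second substrate <-> dormant form; second substrate + partner -> second product; target <-> isomer of the product

* which flask leads in share of target in target plus isomer of the product ("all alike" within 1.5 percentage points) (alder / ash / cedar / larch / all alike)
* share of target in target plus isomer of the product at the end, alder
* share of target in target plus isomer of the product at the end, ash
* share of target in target plus isomer of the product at the end, cedar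
* share of target in target plus isomer of the product at the end, larch

We follow one target molecule, which meets one fork after its birth: stay or isomerise. The theta run, read the same way between 2.00 min and 6.00 min, gives 0.0848 min⁻¹ at 75 °C, and carrying the same fall per degree downward gives 0.0565 min⁻¹ at 70 °C.

In larch, if warming takes no time, a molecule born halfway through the cold addition collects 0.329. This exposure, the first-order rate constant summed over the molecule's age, gives exp(−exposure) as its chance of still being target, with the way back ignored. So we reckon 71.9% for larch.

For the flasks held at 90 °C we take the gamma reading at 2.50 min, a share of 60.4%, though [protic impurity] was 13 mM in gamma against 9.60 mM in these flasks. Larch therefore stands higher in our reckoning than the other three.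

The forecast gave 62% for alder, 60% for ash, 63% for cedar and 75% for larch, “so larch leads clearly”.

The flasks give 62.8% for alder, 63.0% for ash, 62.8% for cedar and 77.1% for larch, which leads, and our larch figure lies 5.2 percentage points below it.

    third substrate + partner → third product (k = 0.0800 M⁻¹ s⁻¹, Ea = 69.0 kJ mol⁻¹)
    partner + protic impurity → quenched reagent (k = 0.290 M⁻¹ s⁻¹, Ea = 49.0 kJ mol⁻¹)
    starting material + partner → target (k = 0.330 M⁻¹ s⁻¹, Ea = 44.0 kJ mol⁻¹)
    second substrate ⇌ dormant form (K = 13.0, k = 0.00730 s⁻¹, Ea = 107 kJ mol⁻¹, ΔH = 60.0 kJ mol⁻¹)
    second substrate + partner → second product (k = 0.150 M⁻¹ s⁻¹, Ea = 52.0 kJ mol⁻¹)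
    target ⇌ isomer of the product (K = 4.10, k = 0.00490 s⁻¹, Ea = 94.0 kJ mol⁻¹, ΔH = −6.00 kJ mol⁻¹)
    (constants at 90 °C)

Larch's share corresponds to an exposure of 0.260, against our 0.329. A neighbouring flask is larch with [partner] = 0.080 M, on the same temperatures and times. For a molecule born at the same moment as before, the reckoning gives the same exposure, 0.329, and the same share, 71.9%. That flask gives 76.0%, against 77.1% in larch, while target stands at 59.8% against 32.5% and isomer of the product at 18.9% against 9.68%.

(Readings and results were computed for substances that don't exist; the scatter is artificial.)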